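**Retrosynthetic overview**

1. The target comes from its bis(O-benzyl) ether by hydrogenolysis; the primary acetate comes from selective acetylation of a primary/tertiary diol, itself unmasked from a silyl ether.
2. The oxolane comes from an α-hydroxy-γ-butyrolactone with the same five ring atoms (C=O to CH2 via the lactol and ionic hydrogenation).
3. The tertiary carbinol comes from two successive lactone-enolate reactions, C-benzylation then O-hydroxylation, each anti to the neighbouring CH2OSi group.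
4. The trans-γ-aryl lactone comes from an Evans boron syn-aldol between a succinate-derived N-acyl oxazolidinone and O-benzylvanillin (key C–C bond; sets both CH stereocentres), followed by lactonisation.
5. Ring order: only one ring is built, the γ-lactone, closed right after the aldol and later deoxygenated to the oxolane.

Assumption: the target is taken exactly as drawn, the primary acetate of (2S,3R,4S)-olivil; O-benzylvanillin, (S)-4-benzyloxazolidin-2-one and methyl 4-chloro-4-oxobutanoate are bought.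

**Route**

Step 1
Reactants: 1 4-(benzyloxy)-3-methoxybenzaldehyde
Product: 2 [4-(benzyloxy)-3-methoxyphenyl]methanol
Conditions: NaBH4, MeOH, 0 °C → rt
Reagents that add atoms: none
Why: Borohydride reduction of an aryl aldehyde gives the benzylic alcohol cleanly and leaves the benzyl ether alone; no stereocentre is formed.

Step 2
Reactants: 2 [4-(benzyloxy)-3-methoxyphenyl]methanol
Product: 3 1-(benzyloxy)-4-(bromomethyl)-2-methoxybenzene
Conditions: PBr3 (0.4 equiv), Et2O, 0 °C; used crude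
Reagents that add atoms: phosphorus tribromide, BrP(Br)Br
Why: Alcohol-to-bromide substitution via the phosphite ester is fast for an electron-rich benzylic alcohol, and the labile bromide is used at once.

Step 3
Reactants: 4 (4S)-4-benzyl-1,3-oxazolidin-2-one; 5 methyl 4-chloro-4-oxobutanoate
Product: 7 methyl 4-[(4S)-4-benzyl-2-oxo-1,3-oxazolidin-3-yl]-4-oxobutanoate, via N-lithio oxazolidinone 6 (not isolated)
Conditions: n-BuLi, THF, −78 °C; then 5, −78 → 0 °C
Reagents that add atoms: none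
Why: N-acylation of the lithiated Evans auxiliary by the acid chloride is far faster at −78 °C than attack on the methyl ester, so only the imide forms.

Step 4
Reactants: 7 methyl 4-[(4S)-4-benzyl-2-oxo-1,3-oxazolidin-3-yl]-4-oxobutanoate; 1 4-(benzyloxy)-3-methoxybenzaldehyde
Product: 9 methyl (3S,4S)-3-{[(4S)-4-benzyl-2-oxo-1,3-oxazolidin-3-yl]carbonyl}-4-[4-(benzyloxy)-3-methoxyphenyl]-4-hydroxybutanoate, via dibutylboron Z-enolate 8 (not isolated)
Conditions: Bu2BOTf, iPr2NEt, CH2Cl2, 0 °C; then 1, −78 → 0 °C; pH 7 buffer, MeOH, 30% H2O2, 0 °C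
Reagents that add atoms: none
Why: In this Evans boron syn-aldol the Z-enolate of the imide (enolised in preference to the remote ester) reacts through a Zimmerman–Traxler chair on the face away from the 4-benzyl group, so the (S)-auxiliary sets both new centres as (3S,4S).

Step 5
Reactants: 9 the syn-aldol adduct
Product: 10 (4S)-4-benzyl-3-{[(2S,3S)-2-[4-(benzyloxy)-3-methoxyphenyl]-5-oxooxolan-3-yl]carbonyl}-1,3-oxazolidin-2-one (2,3-trans)
Conditions: PPTS (10 mol%), toluene, 60 °C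
Reagents that add atoms: none
Why: Acid-catalysed γ-lactonisation of the benzylic hydroxyl onto the methyl ester closes the five-membered ring without touching either stereocentre, and the syn adduct necessarily gives the 2,3-trans lactone (any adduct that lactonised during step 4 is simply carried through).

Step 6
Reactants: 10 the lactone imide
Product: 12 (2S,3S)-2-[4-(benzyloxy)-3-methoxyphenyl]-5-oxooxolane-3-carboxylic acid, via lithium percarboxylate 11 (not isolated)
Conditions: LiOH, 30% H2O2, THF/H2O (3:1), 0 °C; aq. Na2SO3; HCl to pH 2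
Reagents that add atoms: hydrogen peroxide, OO
Why: In this Evans LiOOH cleavage hydroperoxide attacks the exocyclic imide carbonyl selectively, sulfite reduces the peracid, and acidification recloses any opened lactone, so the auxiliary is recovered without epimerisation at 0 °C.

Step 7
Reactants: 12 the lactone acid
Product: 13 (4R,5S)-5-[4-(benzyloxy)-3-methoxyphenyl]-4-(hydroxymethyl)oxolan-2-one
Conditions: BH3·SMe2, THF, 0 °C → rt; MeOH quench
Reagents that add atoms: none
Why: Borane reduces a free carboxylic acid much faster than a lactone (chemoselective acid reduction), leaving both stereocentres intact.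

Step 8
Reactants: 13 the hydroxymethyl lactone
Product: 14 (4R,5S)-5-[4-(benzyloxy)-3-methoxyphenyl]-4-{[(tert-butyldiphenylsilyl)oxy]methyl}oxolan-2-one
Conditions: TBDPSCl, imidazole, CH2Cl2, 0 °C → rt
Reagents that add atoms: tert-butyl(chloro)diphenylsilane, CC(C)(C)[Si](Cl)(c1ccccc1)c1ccccc1
Why: Standard silylation of the primary alcohol gives a bulky ether that survives enolate chemistry, DIBAL-H and cold BF3 and shields one face of the lactone.

Step 9
Reactants: 14 the silyl-protected lactone; 3 1-(benzyloxy)-4-(bromomethyl)-2-methoxybenzene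
Product: 16 (3S,4R,5S)-3-[4-(benzyloxy)-3-methoxybenzyl]-5-[4-(benzyloxy)-3-methoxyphenyl]-4-{[(tert-butyldiphenylsilyl)oxy]methyl}oxolan-2-one, via lithium enolate 15 (not isolated)
Conditions: LiHMDS, THF, −78 °C; then 3, −78 → −30 °C
Reagents that add atoms: none
Why: In this lactone enolate alkylation the reactive benzylic bromide enters anti to the adjacent CH2OTBDPS group (1,2-induction), placing the benzyl group trans to it.

Step 10
Reactants: 16 the α-benzyl lactone
Product: 18 (3S,4R,5S)-3-[4-(benzyloxy)-3-methoxybenzyl]-5-[4-(benzyloxy)-3-methoxyphenyl]-4-{[(tert-butyldiphenylsilyl)oxy]methyl}-3-hydroxyoxolan-2-one, via potassium enolate 17 (not isolated)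
Conditions: KHMDS, THF, −78 °C; 2-(phenylsulfonyl)-3-phenyloxaziridine, −78 °C; AcOH quench
Reagents that add atoms: 2-(phenylsulfonyl)-3-phenyloxaziridine (Davis reagent), O=S(=O)(c1ccccc1)N1OC1c1ccccc1
Why: In this Davis enolate hydroxylation the oxygen is again delivered anti to the CH2OTBDPS group, so the hydroxyl ends trans and the benzyl cis to it, which is the carbinol configuration of the target.

Step 11
Reactants: 18 the α-hydroxy lactone
Product: 19 (3S,4R,5S)-3-[4-(benzyloxy)-3-methoxybenzyl]-5-[4-(benzyloxy)-3-methoxyphenyl]-4-{[(tert-butyldiphenylsilyl)oxy]methyl}oxolane-2,3-diol (anomer mixture)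
Conditions: DIBAL-H (2.5 equiv), CH2Cl2, −78 °C; Rochelle salt work-up
Reagents that add atoms: none
Why: DIBAL-H half-reduction of a γ-lactone stops at the lactol at −78 °C because the aluminium hemiacetal is stable, with one equivalent consumed by the tertiary hydroxyl.

Step 12
Reactants: 19 the lactol
Product: 20 (3S,4R,5S)-3-[4-(benzyloxy)-3-methoxybenzyl]-5-[4-(benzyloxy)-3-methoxyphenyl]-4-{[(tert-butyldiphenylsilyl)oxy]methyl}oxolan-3-ol
Conditions: Et3SiH, BF3·OEt2, CH2Cl2, −78 → −40 °C; aq. NaHCO3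
Reagents that add atoms: none
Why: In this ionic hydrogenation BF3 ionises the lactol to the cyclic oxocarbenium ion and triethylsilane reduces it to the ring CH2, while at or below −40 °C the benzylic ring C–O bond and the three stereocentres are left alone.

Step 13
Reactants: 20 the silyl-protected oxolane
Product: 21 (3S,4R,5S)-3-[4-(benzyloxy)-3-methoxybenzyl]-5-[4-(benzyloxy)-3-methoxyphenyl]-4-(hydroxymethyl)oxolan-3-ol
Conditions: TBAF, THF, 0 °C → rt
Reagents that add atoms: none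
Why: Fluoride desilylation frees the primary alcohol while the benzyl ethers and the tertiary alcohol are inert.

Step 14
Reactants: 21 the primary/tertiary diol
Product: 22 [(2S,3R,4S)-4-[4-(benzyloxy)-3-methoxybenzyl]-2-[4-(benzyloxy)-3-methoxyphenyl]-4-hydroxyoxolan-3-yl]methyl acetate
Conditions: Ac2O (1.1 equiv), pyridine, CH2Cl2, 0 °C → rt
Reagents that add atoms: acetic anhydride, CC(=O)OC(C)=O
Why: Acylation is selective for the primary hydroxyl because the hindered tertiary alcohol does not react with Ac2O/pyridine under these conditions and both phenols are still benzyl-protected.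

Step 15
Reactants: 22 the bis(O-benzyl) monoacetate
Product: 23 olivil monoacetate, [(2S,3R,4S)-4-hydroxy-4-(4-hydroxy-3-methoxybenzyl)-2-(4-hydroxy-3-methoxyphenyl)oxolan-3-yl]methyl acetate
Conditions: H2 (1 atm), 10% Pd/C, EtOAc, rt, stopped at full conversion
Reagents that add atoms: none
Why: Catalytic hydrogenolysis of the two aryl benzyl ethers under neutral conditions is faster than cleavage of the cyclic benzylic ether and leaves the acetate and all stereocentres unchanged.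

**Compound list**

1 | 4-(benzyloxy)-3-methoxybenzaldehyde (O-benzylvanillin) | O=Cc1ccc(OCc2ccccc2)c(OC)c1 | starting material
2 | [4-(benzyloxy)-3-methoxyphenyl]methanol | OCc1ccc(OCc2ccccc2)c(OC)c1 | intermediate
3 | 1-(benzyloxy)-4-(bromomethyl)-2-methoxybenzene | BrCc1ccc(OCc2ccccc2)c(OC)c1 | intermediate
4 | (4S)-4-benzyl-1,3-oxazolidin-2-one | O=C1N[C@@H](Cc2ccccc2)CO1 | starting material
5 | methyl 4-chloro-4-oxobutanoate | COC(=O)CCC(Cl)=O | starting material
6 | N-lithio derivative of 4 | [Li]N1[C@@H](Cc2ccccc2)COC1=O | intermediate (not isolated)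
7 | methyl 4-[(4S)-4-benzyl-2-oxo-1,3-oxazolidin-3-yl]-4-oxobutanoate | COC(=O)CCC(=O)N1[C@@H](Cc2ccccc2)COC1=O | intermediate
8 | (Z)-dibutylboron enolate of 7 | COC(=O)C/C=C(\OB(CCCC)CCCC)N1[C@@H](Cc2ccccc2)COC1=O | intermediate (not isolated)
9 | methyl (3S,4S)-3-{[(4S)-4-benzyl-2-oxo-1,3-oxazolidin-3-yl]carbonyl}-4-[4-(benzyloxy)-3-methoxyphenyl]-4-hydroxybutanoate | COC(=O)C[C@@H]([C@H](O)c1ccc(OCc2ccccc2)c(OC)c1)C(=O)N1[C@@H](Cc2ccccc2)COC1=O | intermediate
10 | (4S)-4-benzyl-3-{[(2S,3S)-2-[4-(benzyloxy)-3-methoxyphenyl]-5-oxooxolan-3-yl]carbonyl}-1,3-oxazolidin-2-one | O=C1O[C@H](c2ccc(OCc3ccccc3)c(OC)c2)[C@@H](C(=O)N2[C@@H](Cc3ccccc3)COC2=O)C1 | intermediate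
11 | lithium (2S,3S)-2-[4-(benzyloxy)-3-methoxyphenyl]-5-oxooxolane-3-carboperoxoate | O=C1O[C@H](c2ccc(OCc3ccccc3)c(OC)c2)[C@@H](C(=O)O[O-])C1.[Li+] | intermediate (not isolated)
12 | (2S,3S)-2-[4-(benzyloxy)-3-methoxyphenyl]-5-oxooxolane-3-carboxylic acid | O=C1O[C@H](c2ccc(OCc3ccccc3)c(OC)c2)[C@@H](C(=O)O)C1 | intermediate
13 | (4R,5S)-5-[4-(benzyloxy)-3-methoxyphenyl]-4-(hydroxymethyl)oxolan-2-one | O=C1O[C@H](c2ccc(OCc3ccccc3)c(OC)c2)[C@@H](CO)C1 | intermediate
14 | (4R,5S)-5-[4-(benzyloxy)-3-methoxyphenyl]-4-{[(tert-butyldiphenylsilyl)oxy]methyl}oxolan-2-one | O=C1O[C@H](c2ccc(OCc3ccccc3)c(OC)c2)[C@@H](CO[Si](c2ccccc2)(c2ccccc2)C(C)(C)C)C1 | intermediate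
15 | lithium enolate of 14 | [Li]OC1=C[C@H](CO[Si](c2ccccc2)(c2ccccc2)C(C)(C)C)[C@@H](c2ccc(OCc3ccccc3)c(OC)c2)O1 | intermediate (not isolated)
16 | (3S,4R,5S)-3-[4-(benzyloxy)-3-methoxybenzyl]-5-[4-(benzyloxy)-3-methoxyphenyl]-4-{[(tert-butyldiphenylsilyl)oxy]methyl}oxolan-2-one | COc1cc(C[C@@H]2C(=O)O[C@H](c3ccc(OCc4ccccc4)c(OC)c3)[C@H]2CO[Si](c3ccccc3)(c3ccccc3)C(C)(C)C)ccc1OCc1ccccc1 | intermediate
17 | potassium enolate of 16 | [K]OC1=C(Cc2ccc(OCc3ccccc3)c(OC)c2)[C@H](CO[Si](c2ccccc2)(c2ccccc2)C(C)(C)C)[C@@H](c2ccc(OCc3ccccc3)c(OC)c2)O1 | intermediate (not isolated)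
18 | (3S,4R,5S)-3-[4-(benzyloxy)-3-methoxybenzyl]-5-[4-(benzyloxy)-3-methoxyphenyl]-4-{[(tert-butyldiphenylsilyl)oxy]methyl}-3-hydroxyoxolan-2-one | COc1cc(C[C@@]2(O)C(=O)O[C@H](c3ccc(OCc4ccccc4)c(OC)c3)[C@H]2CO[Si](c3ccccc3)(c3ccccc3)C(C)(C)C)ccc1OCc1ccccc1 | intermediate
19 | (3S,4R,5S)-3-[4-(benzyloxy)-3-methoxybenzyl]-5-[4-(benzyloxy)-3-methoxyphenyl]-4-{[(tert-butyldiphenylsilyl)oxy]methyl}oxolane-2,3-diol (anomer mixture) | COc1cc(C[C@@]2(O)C(O)O[C@H](c3ccc(OCc4ccccc4)c(OC)c3)[C@H]2CO[Si](c3ccccc3)(c3ccccc3)C(C)(C)C)ccc1OCc1ccccc1 | intermediate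
20 | (3S,4R,5S)-3-[4-(benzyloxy)-3-methoxybenzyl]-5-[4-(benzyloxy)-3-methoxyphenyl]-4-{[(tert-butyldiphenylsilyl)oxy]methyl}oxolan-3-ol | COc1cc(C[C@@]2(O)CO[C@H](c3ccc(OCc4ccccc4)c(OC)c3)[C@H]2CO[Si](c3ccccc3)(c3ccccc3)C(C)(C)C)ccc1OCc1ccccc1 | intermediate
21 | (3S,4R,5S)-3-[4-(benzyloxy)-3-methoxybenzyl]-5-[4-(benzyloxy)-3-methoxyphenyl]-4-(hydroxymethyl)oxolan-3-ol | COc1cc(C[C@@]2(O)CO[C@H](c3ccc(OCc4ccccc4)c(OC)c3)[C@H]2CO)ccc1OCc1ccccc1 | intermediate
22 | [(2S,3R,4S)-4-[4-(benzyloxy)-3-methoxybenzyl]-2-[4-(benzyloxy)-3-methoxyphenyl]-4-hydroxyoxolan-3-yl]methyl acetate | COc1cc(C[C@@]2(O)CO[C@H](c3ccc(OCc4ccccc4)c(OC)c3)[C@H]2COC(C)=O)ccc1OCc1ccccc1 | intermediate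
23 | olivil monoacetate, [(2S,3R,4S)-4-hydroxy-4-(4-hydroxy-3-methoxybenzyl)-2-(4-hydroxy-3-methoxyphenyl)oxolan-3-yl]methyl acetate | COc1cc(C[C@@]2(O)CO[C@H](c3ccc(O)c(OC)c3)[C@H]2COC(C)=O)ccc1O | target

**Totals**

Total step count: 15.
Longest linear sequence: 13 steps (steps 3–15, from 4 and 5); steps 1–2 are a two-step branch that supplies bromide 3 for step 9.

**Three steps most likely to fail**

Step 4 (aldol of the ester-bearing imide; the ester may disturb boron enolisation or the adduct may lactonise unevenly). The fallback sets out from 4 and 1 and comes back at 10; it masks the carboxyl as an alkene. Auxiliary 4 is N-acylated (n-BuLi, pent-4-enoyl chloride, THF, −78 °C) to (4S)-4-benzyl-3-(pent-4-enoyl)-1,3-oxazolidin-2-one F1. The same Bu2BOTf/iPr2NEt aldol with 1 gives the syn adduct (4S)-4-benzyl-3-{(2S)-2-[(S)-[4-(benzyloxy)-3-methoxyphenyl](hydroxy)methyl]pent-4-enoyl}-1,3-oxazolidin-2-one F2. Lemieux–Johnson cleavage of the vinyl group (cat. OsO4, NaIO4, 2,6-lutidine, dioxane/H2O) gives the aldehyde as its ring tautomer, the lactol (4S)-4-benzyl-3-{[(2S,3S)-2-[4-(benzyloxy)-3-methoxyphenyl]-5-hydroxyoxolan-3-yl]carbonyl}-1,3-oxazolidin-2-one F3. Oxidation of the lactol (TEMPO, PhI(OAc)2, CH2Cl2) gives 10.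

Step 10 (hydroxylation of a hindered, fully substituted enolate; conversion or facial selectivity may be poor). The fallback sets out from 14 and comes back at 18; it fixes the carbinol by epoxidation and builds the benzyl C–C bond by epoxide opening.
- The enolate of 14 (LiHMDS, −78 °C) is trapped with Eschenmoser's salt to give the Mannich base (3R,4R,5S)-5-[4-(benzyloxy)-3-methoxyphenyl]-4-{[(tert-butyldiphenylsilyl)oxy]methyl}-3-[(dimethylamino)methyl]oxolan-2-one F4.
- MeI gives the trimethylammonium iodide of that Mannich base F5, which loses trimethylamine on stirring with aq. NaHCO3 to give (4R,5S)-5-[4-(benzyloxy)-3-methoxyphenyl]-4-{[(tert-butyldiphenylsilyl)oxy]methyl}-3-methylideneoxolan-2-one F6.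
- Dimethyldioxirane in acetone epoxidises the exocyclic alkene anti to the CH2OTBDPS group, giving (3R,6S,7R)-6-[4-(benzyloxy)-3-methoxyphenyl]-7-{[(tert-butyldiphenylsilyl)oxy]methyl}-1,5-dioxaspiro[2.4]heptan-4-one F7.
- [4-(Benzyloxy)-3-methoxyphenyl]magnesium bromide F8, made from 1-(benzyloxy)-4-bromo-2-methoxybenzene and Mg in THF, opens the epoxide at its CH2 terminus with catalytic CuI at −40 °C and gives 18.

Step 12 (ionic reduction; the oxocarbenium ion next to the carbinol forms sluggishly, and warming risks ionising or reductively opening the electron-rich benzylic ether). The fallback sets out from 18 and comes back at 20; it opens the ring and recloses it at the benzylic carbon. LiAlH4 (THF, 0 °C) reduces the lactone to (2S,3R)-2-[4-(benzyloxy)-3-methoxybenzyl]-3-{(S)-[4-(benzyloxy)-3-methoxyphenyl](hydroxy)methyl}-4-[(tert-butyldiphenylsilyl)oxy]butane-1,2-diol F9. Catalytic camphorsulfonic acid (CH2Cl2, 0 °C, short reaction time) ionises the p-alkoxybenzylic alcohol, and the primary hydroxyl closes the oxolane 5-exo under thermodynamic control to the 2,3-trans isomer 20. The reaction is stopped early to avoid Friedel–Crafts closure onto the other arene.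

Further compounds

F1 | step 4 | (4S)-4-benzyl-3-(pent-4-enoyl)-1,3-oxazolidin-2-one | C=CCCC(=O)N1[C@@H](Cc2ccccc2)COC1=O
F2 | step 4 | (4S)-4-benzyl-3-{(2S)-2-[(S)-[4-(benzyloxy)-3-methoxyphenyl](hydroxy)methyl]pent-4-enoyl}-1,3-oxazolidin-2-one | C=CC[C@@H]([C@H](O)c1ccc(OCc2ccccc2)c(OC)c1)C(=O)N1[C@@H](Cc2ccccc2)COC1=O
F3 | step 4 | (4S)-4-benzyl-3-{[(2S,3S)-2-[4-(benzyloxy)-3-methoxyphenyl]-5-hydroxyoxolan-3-yl]carbonyl}-1,3-oxazolidin-2-one (anomer mixture) | OC1O[C@H](c2ccc(OCc3ccccc3)c(OC)c2)[C@@H](C(=O)N2[C@@H](Cc3ccccc3)COC2=O)C1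
F4 | step 10 | (3R,4R,5S)-5-[4-(benzyloxy)-3-methoxyphenyl]-4-{[(tert-butyldiphenylsilyl)oxy]methyl}-3-[(dimethylamino)methyl]oxolan-2-one | CN(C)C[C@@H]1C(=O)O[C@H](c2ccc(OCc3ccccc3)c(OC)c2)[C@H]1CO[Si](c1ccccc1)(c1ccccc1)C(C)(C)C
F5 | step 10 | trimethylammonium iodide of F4 | C[N+](C)(C)C[C@@H]1C(=O)O[C@H](c2ccc(OCc3ccccc3)c(OC)c2)[C@H]1CO[Si](c1ccccc1)(c1ccccc1)C(C)(C)C.[I-]
F6 | step 10 | (4R,5S)-5-[4-(benzyloxy)-3-methoxyphenyl]-4-{[(tert-butyldiphenylsilyl)oxy]methyl}-3-methylideneoxolan-2-one | C=C1C(=O)O[C@H](c2ccc(OCc3ccccc3)c(OC)c2)[C@H]1CO[Si](c1ccccc1)(c1ccccc1)C(C)(C)C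
F7 | step 10 | (3R,6S,7R)-6-[4-(benzyloxy)-3-methoxyphenyl]-7-{[(tert-butyldiphenylsilyl)oxy]methyl}-1,5-dioxaspiro[2.4]heptan-4-one (epoxide O trans to CH2OTBDPS) | O1C[C@]12C(=O)O[C@H](c3ccc(OCc4ccccc4)c(OC)c3)[C@H]2CO[Si](c1ccccc1)(c1ccccc1)C(C)(C)C
F8 | step 10 | [4-(benzyloxy)-3-methoxyphenyl]magnesium bromide | COc1cc([Mg]Br)ccc1OCc1ccccc1
F9 | step 12 | (2S,3R)-2-[4-(benzyloxy)-3-methoxybenzyl]-3-{(S)-[4-(benzyloxy)-3-methoxyphenyl](hydroxy)methyl}-4-[(tert-butyldiphenylsilyl)oxy]butane-1,2-diol | COc1cc(C[C@@](O)(CO)[C@H](CO[Si](c2ccccc2)(c2ccccc2)C(C)(C)C)[C@H](O)c2ccc(OCc3ccccc3)c(OC)c2)ccc1OCc1ccccc1
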